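## Retrosynthetic overview

1. Target: ring A carries C1–CO2H between C2–OMe and C6–O–C1′ (ring B), the (R)-CH(OH)CH2C(CH3)2OH chain on C3, and H on C4 and C5. C1′ of ring B lies between C2′–OH and C6′–CH2OH. The strategy rests on the meta pair of oxygens on C2 and C6 with C1 between them and C3 substituted: a vinylketene and an alkynyl ether give exactly this pattern, so the crowded O–C1′ ether can be made at an sp carbon before ring A exists.
2. Late changes: C1–CO2H from C1–CH2O-PMB (DDQ, then two oxidations), C2–OMe from the C2 phenol, then removal of allyl, silyl and acetonide groups.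
3. Key disconnection: ring A (bonds C1–C2, C2–C3, C4–C5, C5–C6) into the ring B aryloxyalkyne ArBO–C≡C–CH2O-PMB (C1 and C6) and an (E)-diazo enone carrying the (4R)-dioxane (C2 to C5 and the stereocentre).
4. Aryloxyalkyne from the ring B phenol, trichloroethylene and formaldehyde; ring B phenol from creosol (formylation, demethylation, selective allylation, reduction, silylation).
5. Diazo enone from ethyl (R)-4-chloro-3-hydroxybutanoate (MeMgCl, sulfonium ylide homologation, acetonide, cross-metathesis, diazo transfer). Ring order: ring B is bought with creosol; ring A is the only ring built and is formed last.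

Key step: step 14

Remark on the chemistry: the chain stereocentre is taken from the chiral pool, because hydration of a glyoxylate–isobutene ene adduct would give a tertiary γ-hydroxy ester that lactonises before a 1,3-acetonide can be closed; the C–O bond of the carbinol is never broken and its descriptor stays (R) throughout.

Abbreviations: ArBO = 2-(allyloxy)-6-{[(tert-butyldimethylsilyl)oxy]methyl}-4-methylphenoxy (the aryloxy group of the ring B phenol made in step 5); PMB = 4-methoxybenzyl; TBS = tert-butyldimethylsilyl.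

## Route

Step 1
Reactants: 1 2-methoxy-4-methylphenol (creosol)
Product: 2 2-hydroxy-3-methoxy-5-methylbenzaldehyde
Conditions: (CH2O)n, MgCl2, Et3N, MeCN, reflux
Reagents that add atoms: paraformaldehyde (as formaldehyde), C=O
Why: Magnesium-phenoxide-directed ortho-formylation (Casnati–Skattebøl reaction) can only occur at the single free position ortho to the hydroxyl, and a second formaldehyde oxidises the benzylic alkoxide to the aldehyde.

Step 2
Reactants: 2 2-hydroxy-3-methoxy-5-methylbenzaldehyde
Product: 3 2,3-dihydroxy-5-methylbenzaldehyde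
Conditions: BBr3, CH2Cl2, −78 → 0 °C; then H2O
Reagents that add atoms: none
Why: Lewis-acid demethylation of the aryl methyl ether by bromide attack on the O-methyl of the borate complex should leave the aldehyde and the ring methyl untouched.

Step 3
Reactants: 3 2,3-dihydroxy-5-methylbenzaldehyde
Product: 4 3-(allyloxy)-2-hydroxy-5-methylbenzaldehyde
Conditions: NaH (2.2 equiv), DMSO, 20 °C; allyl bromide (1.0 equiv); then aq. HCl
Reagents that add atoms: allyl bromide, C=CCBr
Why: In the dianion the C3 phenoxide is the more nucleophilic oxygen because the C2 phenoxide is delocalised into and chelated by the ortho formyl group, so one equivalent of halide should give the 3-O-allyl ether (Williamson etherification).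

Step 4
Reactants: 4 3-(allyloxy)-2-hydroxy-5-methylbenzaldehyde
Product: 5 2-(allyloxy)-6-(hydroxymethyl)-4-methylphenol
Conditions: NaBH4, MeOH/THF, 0 °C
Reagents that add atoms: none
Why: Borohydride reduction of the aldehyde to the benzylic alcohol does not affect the allyl ether or the phenol.

Step 5
Reactants: 5 2-(allyloxy)-6-(hydroxymethyl)-4-methylphenol
Product: 6 2-(allyloxy)-6-{[(tert-butyldimethylsilyl)oxy]methyl}-4-methylphenol (ring B phenol ArBO–H)
Conditions: TBSCl (1.05 equiv), imidazole, CH2Cl2, 0 °C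
Reagents that add atoms: tert-butyldimethylsilyl chloride, CC(C)(C)[Si](C)(C)Cl
Why: The primary benzylic hydroxyl is silylated much faster than the hydrogen-bonded phenol flanked by two ortho groups (selective silyl ether formation), leaving the C1′ oxygen free.

Step 6
Reactants: 6 ring B phenol ArBO–H; 7 trichloroethylene
Product: 8 (E)-1,2-dichlorovinyl ether ArBO–CCl=CHCl
Conditions: K2CO3, DMF, 70 °C
Reagents that add atoms: none
Why: Base converts trichloroethylene to dichloroacetylene, to which the phenoxide adds anti (addition–elimination vinylation), a union at a slim sp carbon that the two ortho substituents of ring B cannot block.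

Step 7
Reactants: 8 (E)-1,2-dichlorovinyl ether ArBO–CCl=CHCl
Product: 11 3-(ArBO)prop-2-yn-1-ol, via chloroethynyl ether 9 (not isolated), via lithium acetylide 10 (not isolated)
Conditions: n-BuLi (2.3 equiv), THF, −78 → −40 °C; (CH2O)n, −78 → 20 °C; then H2O
Reagents that add atoms: paraformaldehyde (as formaldehyde), C=O
Why: Deprotonation and loss of LiCl give 9, chlorine–lithium exchange gives 10 and 1,2-addition to formaldehyde gives the propargylic alcohol (dichlorovinyl ether to alkynyl ether conversion, then acetylide hydroxymethylation), at temperatures where the allyl and silyl ethers are inert.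

Step 8
Reactants: 11 3-(ArBO)prop-2-yn-1-ol
Product: 12 aryloxyalkyne ArBO–C≡C–CH2O-PMB
Conditions: NaH, 4-MeOC6H4CH2Cl, Bu4NI (cat.), THF/DMF, 0 → 20 °C
Reagents that add atoms: 4-methoxybenzyl chloride, COc1ccc(CCl)cc1
Why: Williamson etherification of the sodium alkoxide proceeds under basic conditions, which the acid-sensitive ynol ether tolerates.

Step 9
Reactants: 13 ethyl (R)-4-chloro-3-hydroxybutanoate
Product: 14 (R)-1-chloro-4-methylpentane-2,4-diol
Conditions: MeMgCl (3.3 equiv), THF, −20 → 0 °C; then H2O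
Reagents that add atoms: methylmagnesium chloride, C[Mg]Cl
Why: Double Grignard addition to the ester (after deprotonation of the hydroxyl) gives the tertiary alcohol, the magnesium chlorohydrin alkoxide should not close to the epoxide at 0 °C, and the stereocentre is not involved.

Step 10
Reactants: 14 (R)-1-chloro-4-methylpentane-2,4-diol
Product: 16 (R)-5-methylhex-1-ene-3,5-diol, via epoxide 15 (not isolated)
Conditions: n-BuLi (2.0 equiv), THF, −40 → 0 °C; then Me3S+ I−/n-BuLi (3 equiv, preformed ylide), THF, −10 → 20 °C; then H2O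
Reagents that add atoms: trimethylsulfonium iodide, C[S+](C)C.[I-]
Why: The lithium alkoxide displaces chloride to give 15 without touching the C–O bond of the stereocentre, and dimethylsulfonium methylide opens 15 at the terminal carbon and leaves as dimethyl sulfide on ylide-mediated elimination (Corey–Chaykovsky-type one-carbon homologation of an epoxide to an allylic alcohol), so the (R)-configuration is carried over.

Step 11
Reactants: 16 (R)-5-methylhex-1-ene-3,5-diol
Product: 17 (6R)-6-ethenyl-2,2,4,4-tetramethyl-1,3-dioxane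
Conditions: 2-methoxypropene, PPTS (cat.), CH2Cl2, 0 °C; then Et3N
Reagents that add atoms: 2-methoxypropene, COC(C)=C
Why: Acid-catalysed ketalisation with the enol ether closes the six-membered 1,3-dioxane across the secondary and tertiary hydroxyls (acetonide formation) without affecting the stereocentre.

Step 12
Reactants: 17 (6R)-6-ethenyl-2,2,4,4-tetramethyl-1,3-dioxane; 18 methyl vinyl ketone
Product: 19 (3E)-4-[(4R)-2,2,6,6-tetramethyl-1,3-dioxan-4-yl]but-3-en-2-one
Conditions: 18 (4 equiv), RuCl2(H2IMes)(=CH–C6H4-2-OiPr) (second-generation Hoveyda–Grubbs catalyst, 3 mol %), CH2Cl2, 40 °C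
Reagents that add atoms: none
Why: Olefin cross-metathesis between the terminal allylic alkene and excess enone should give the thermodynamically preferred (E)-enone with loss of ethene.

Step 13
Reactants: 19 (3E)-4-[(4R)-2,2,6,6-tetramethyl-1,3-dioxan-4-yl]but-3-en-2-one
Product: 21 (3E)-1-diazo-4-[(4R)-2,2,6,6-tetramethyl-1,3-dioxan-4-yl]but-3-en-2-one, via trifluoroacetyl diketone 20 (not isolated)
Conditions: LiN(SiMe3)2, THF, −78 °C; CF3CO2CH2CF3; aq. HCl; then MsN3, Et3N, H2O, MeCN, 20 °C
Reagents that add atoms: methanesulfonyl azide, CS(=O)(=O)N=[N+]=[N-]; 2,2,2-trifluoroethyl trifluoroacetate (its atoms stay only in 20), O=C(OCC(F)(F)F)C(F)(F)F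
Why: The kinetic lithium enolate of the methyl ketone is trifluoroacetylated and the activated 1,3-diketone 20 undergoes detrifluoroacetylative diazo transfer, the standard mild entry to α′-diazo enones.

Step 14
Reactants: 12 aryloxyalkyne ArBO–C≡C–CH2O-PMB; 21 (3E)-1-diazo-4-[(4R)-2,2,6,6-tetramethyl-1,3-dioxan-4-yl]but-3-en-2-one
Product: 26 ring A phenol 3-(ArBO)-2-[(PMB-oxy)methyl]-6-[(4R)-2,2,6,6-tetramethyl-1,3-dioxan-4-yl]phenol, via vinylketene 22 (not isolated), via 4-alkenylcyclobutenone 23 (not isolated), via dienylketene 24 (not isolated), via cyclohexa-2,4-dienone 25 (not isolated)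
Conditions: 21 (1.2 equiv), hν (300–350 nm, Pyrex), degassed ClCH2CH2Cl, 20 °C; then 80 °C
Reagents that add atoms: none
Why: Light expels N2 from 21 and the alkenyl group migrates (photochemical Wolff rearrangement, which forms C4–C5) to give vinylketene 22; the alkyne carbon of 12 remote from oxygen attacks the ketene carbonyl carbon and a regioselective [2+2] cycloaddition closes cyclobutenone 23 (C1–C2 and C5–C6). This is the Danheiser benzannulation in its diazo ketone form, known for alkynyl ethers, siloxyalkynes and ynamides. Warming opens 23 by a reversible four-electron electrocyclic ring opening to dienylketene 24, and ring A is closed by a six-electron electrocyclisation (C2–C3) to dienone 25, which tautomerises to phenol 26. No stereocentre is created in the product, since the sp3 ring carbons of 23 and 25 are lost on aromatisation, and the (R)-centre of the dioxane lies outside the reacting π system. The one selectivity needed is the regiochemistry of the ketene–alkyne union, secured by oxygen polarisation of the aryloxyalkyne, which places OAr on C6 and CH2O-PMB on C1, while the connectivity of 21 places the dioxane on C3. The ynol ether is far more nucleophilic toward the ketene than the allyl ether alkene, and light above 300 nm is absorbed by the diazo enone and hardly by the aryl ethers.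

Step 15
Reactants: 26 ring A phenol
Product: 27 ring A methyl ether (C2–OMe; C1–CH2O-PMB; C6–OArB; C3–(4R)-dioxanyl)
Conditions: MeI, K2CO3, DMF, 20–40 °C
Reagents that add atoms: iodomethane, CI
Why: Williamson O-methylation of the hindered C2 phenoxide, the only acidic site of 26.

Step 16
Reactants: 27 ring A methyl ether
Product: 28 ring A benzylic alcohol {6-(ArBO)-2-methoxy-3-[(4R)-2,2,6,6-tetramethyl-1,3-dioxan-4-yl]phenyl}methanol
Conditions: DDQ, CH2Cl2/pH 7 phosphate buffer, 0 °C
Reagents that add atoms: none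
Why: DDQ removes a hydride from the p-methoxybenzylic position and water hydrolyses the oxocarbenium ion (oxidative PMB cleavage), the buffer protecting the acetonide and silyl ether, and any over-oxidation of 28 to the aldehyde is harmless because that aldehyde is the next intermediate.

Step 17
Reactants: 28 ring A benzylic alcohol
Product: 29 6-(ArBO)-2-methoxy-3-[(4R)-2,2,6,6-tetramethyl-1,3-dioxan-4-yl]benzaldehyde
Conditions: Dess–Martin periodinane, NaHCO3, CH2Cl2, 0 → 20 °C
Reagents that add atoms: none
Why: Dess–Martin oxidation of the primary benzylic alcohol to the aldehyde runs under buffered, non-acidic conditions that spare the acetonide, silyl ether and alkene.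

Step 18
Reactants: 29 ring A aldehyde
Product: 30 6-(ArBO)-2-methoxy-3-[(4R)-2,2,6,6-tetramethyl-1,3-dioxan-4-yl]benzoic acid
Conditions: NaClO2, NaH2PO4, 2-methyl-2-butene, t-BuOH/H2O, 0 → 20 °C
Reagents that add atoms: sodium chlorite, [Na+].[O-]Cl=O
Why: Pinnick oxidation converts the hindered aryl aldehyde to the acid, and excess 2-methyl-2-butene scavenges hypochlorous acid so that the allyl ether and the electron-rich rings are not chlorinated.

Step 19
Reactants: 30 ring A acid allyl ether
Product: 31 6-(2-hydroxy-6-{[(tert-butyldimethylsilyl)oxy]methyl}-4-methylphenoxy)-2-methoxy-3-[(4R)-2,2,6,6-tetramethyl-1,3-dioxan-4-yl]benzoic acid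
Conditions: Pd(PPh3)4 (5 mol %), morpholine, THF, 20 °C
Reagents that add atoms: none
Why: Zerovalent palladium ionises the aryl allyl ether to a π-allyl complex with the phenoxide as leaving group and morpholine captures the allyl group (Tsuji–Trost deallylation), the other ethers and the acetonide being inert.

Step 20
Reactants: 31 ring B phenol acid
Product: 32 6-[2-hydroxy-6-(hydroxymethyl)-4-methylphenoxy]-3-[(1R)-1,3-dihydroxy-3-methylbutyl]-2-methoxybenzoic acid (target)
Conditions: AcOH/THF/H2O (3:1:1), 30 °C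
Reagents that add atoms: none
Why: Mild aqueous acid hydrolyses the strained tetramethyl-1,3-dioxane and the primary silyl ether (acetal and silyl ether hydrolysis) without breaking the benzylic C–O bond, so the (R)-carbinol should be released unchanged.

## Compound list

1 | 2-methoxy-4-methylphenol (creosol) | COc1cc(C)ccc1O | starting material
2 | 2-hydroxy-3-methoxy-5-methylbenzaldehyde | COc1cc(C)cc(C=O)c1O | intermediate
3 | 2,3-dihydroxy-5-methylbenzaldehyde | Oc1cc(C)cc(C=O)c1O | intermediate
4 | 3-(allyloxy)-2-hydroxy-5-methylbenzaldehyde | C=CCOc1cc(C)cc(C=O)c1O | intermediate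
5 | 2-(allyloxy)-6-(hydroxymethyl)-4-methylphenol | C=CCOc1cc(C)cc(CO)c1O | intermediate
6 | 2-(allyloxy)-6-{[(tert-butyldimethylsilyl)oxy]methyl}-4-methylphenol (ArBO–H) | C=CCOc1cc(C)cc(CO[Si](C)(C)C(C)(C)C)c1O | intermediate
7 | trichloroethylene | ClC=C(Cl)Cl | starting material
8 | tert-butyl{[3-(allyloxy)-2-{[(E)-1,2-dichloroethenyl]oxy}-5-methylbenzyl]oxy}dimethylsilane | Cl/C=C(/Cl)Oc1c(OCC=C)cc(C)cc1CO[Si](C)(C)C(C)(C)C | intermediate
9 | chloroethynyl ether ArBO–C≡C–Cl (not isolated) | ClC#COc1c(OCC=C)cc(C)cc1CO[Si](C)(C)C(C)(C)C | intermediate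
10 | lithium acetylide ArBO–C≡C–Li (not isolated) | [Li]C#COc1c(OCC=C)cc(C)cc1CO[Si](C)(C)C(C)(C)C | intermediate
11 | 3-[2-(allyloxy)-6-{[(tert-butyldimethylsilyl)oxy]methyl}-4-methylphenoxy]prop-2-yn-1-ol | OCC#COc1c(OCC=C)cc(C)cc1CO[Si](C)(C)C(C)(C)C | intermediate
12 | tert-butyl{[3-(allyloxy)-2-({3-[(4-methoxybenzyl)oxy]prop-1-yn-1-yl}oxy)-5-methylbenzyl]oxy}dimethylsilane | COc1ccc(COCC#COc2c(OCC=C)cc(C)cc2CO[Si](C)(C)C(C)(C)C)cc1 | intermediate
13 | ethyl (R)-4-chloro-3-hydroxybutanoate | ClC[C@H](O)CC(=O)OCC | starting material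
14 | (R)-1-chloro-4-methylpentane-2,4-diol | ClC[C@H](O)CC(C)(C)O | intermediate
15 | 2-methyl-1-[(2R)-oxiran-2-yl]propan-2-ol (not isolated) | CC(C)(O)C[C@@H]1CO1 | intermediate
16 | (R)-5-methylhex-1-ene-3,5-diol | C=C[C@H](O)CC(C)(C)O | intermediate
17 | (6R)-6-ethenyl-2,2,4,4-tetramethyl-1,3-dioxane | C=C[C@H]1CC(C)(C)OC(C)(C)O1 | intermediate
18 | methyl vinyl ketone | CC(=O)C=C | starting material
19 | (3E)-4-[(4R)-2,2,6,6-tetramethyl-1,3-dioxan-4-yl]but-3-en-2-one | CC(=O)/C=C/[C@H]1CC(C)(C)OC(C)(C)O1 | intermediate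
20 | (5E)-1,1,1-trifluoro-6-[(4R)-2,2,6,6-tetramethyl-1,3-dioxan-4-yl]hex-5-ene-2,4-dione (not isolated) | O=C(CC(=O)C(F)(F)F)/C=C/[C@H]1CC(C)(C)OC(C)(C)O1 | intermediate
21 | (3E)-1-diazo-4-[(4R)-2,2,6,6-tetramethyl-1,3-dioxan-4-yl]but-3-en-2-one | [N-]=[N+]=CC(=O)/C=C/[C@H]1CC(C)(C)OC(C)(C)O1 | intermediate
22 | (3E)-4-[(4R)-2,2,6,6-tetramethyl-1,3-dioxan-4-yl]buta-1,3-dien-1-one, vinylketene (not isolated) | O=C=C/C=C/[C@H]1CC(C)(C)OC(C)(C)O1 | intermediate
23 | 3-(ArBO)-2-{[(4-methoxybenzyl)oxy]methyl}-4-{(E)-2-[(4R)-2,2,6,6-tetramethyl-1,3-dioxan-4-yl]ethenyl}cyclobut-2-en-1-one, both C4 epimers (not isolated) | O=C1C(COCc2ccc(OC)cc2)=C(Oc2c(OCC=C)cc(C)cc2CO[Si](C)(C)C(C)(C)C)C1/C=C/[C@H]1CC(C)(C)OC(C)(C)O1 | intermediate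
24 | dienylketene: 3-(ArBO)-2-{[(4-methoxybenzyl)oxy]methyl}-6-[(4R)-2,2,6,6-tetramethyl-1,3-dioxan-4-yl]hexa-1,3,5-trien-1-one, alkenyl group cis to the ketene carbon, (5E) (not isolated) | O=C=C(COCc1ccc(OC)cc1)/C(Oc1c(OCC=C)cc(C)cc1CO[Si](C)(C)C(C)(C)C)=C\C=C\[C@H]1CC(C)(C)OC(C)(C)O1 | intermediate
25 | 3-(ArBO)-2-{[(4-methoxybenzyl)oxy]methyl}-6-[(4R)-2,2,6,6-tetramethyl-1,3-dioxan-4-yl]cyclohexa-2,4-dien-1-one, both C6 epimers (not isolated) | O=C1C(COCc2ccc(OC)cc2)=C(Oc2c(OCC=C)cc(C)cc2CO[Si](C)(C)C(C)(C)C)C=CC1[C@H]1CC(C)(C)OC(C)(C)O1 | intermediate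
26 | 3-(ArBO)-2-{[(4-methoxybenzyl)oxy]methyl}-6-[(4R)-2,2,6,6-tetramethyl-1,3-dioxan-4-yl]phenol | Oc1c([C@H]2CC(C)(C)OC(C)(C)O2)ccc(Oc2c(OCC=C)cc(C)cc2CO[Si](C)(C)C(C)(C)C)c1COCc1ccc(OC)cc1 | intermediate
27 | methyl ether of 26 (ring A: C2–OMe, C1–CH2O-PMB, C6–OArB, C3–(4R)-dioxanyl) | COc1c([C@H]2CC(C)(C)OC(C)(C)O2)ccc(Oc2c(OCC=C)cc(C)cc2CO[Si](C)(C)C(C)(C)C)c1COCc1ccc(OC)cc1 | intermediate
28 | {6-(ArBO)-2-methoxy-3-[(4R)-2,2,6,6-tetramethyl-1,3-dioxan-4-yl]phenyl}methanol | COc1c([C@H]2CC(C)(C)OC(C)(C)O2)ccc(Oc2c(OCC=C)cc(C)cc2CO[Si](C)(C)C(C)(C)C)c1CO | intermediate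
29 | 6-(ArBO)-2-methoxy-3-[(4R)-2,2,6,6-tetramethyl-1,3-dioxan-4-yl]benzaldehyde | COc1c([C@H]2CC(C)(C)OC(C)(C)O2)ccc(Oc2c(OCC=C)cc(C)cc2CO[Si](C)(C)C(C)(C)C)c1C=O | intermediate
30 | 6-(ArBO)-2-methoxy-3-[(4R)-2,2,6,6-tetramethyl-1,3-dioxan-4-yl]benzoic acid | COc1c([C@H]2CC(C)(C)OC(C)(C)O2)ccc(Oc2c(OCC=C)cc(C)cc2CO[Si](C)(C)C(C)(C)C)c1C(=O)O | intermediate
31 | 6-(2-hydroxy-6-{[(tert-butyldimethylsilyl)oxy]methyl}-4-methylphenoxy)-2-methoxy-3-[(4R)-2,2,6,6-tetramethyl-1,3-dioxan-4-yl]benzoic acid | COc1c([C@H]2CC(C)(C)OC(C)(C)O2)ccc(Oc2c(O)cc(C)cc2CO[Si](C)(C)C(C)(C)C)c1C(=O)O | intermediate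
32 | 6-[2-hydroxy-6-(hydroxymethyl)-4-methylphenoxy]-3-[(1R)-1,3-dihydroxy-3-methylbutyl]-2-methoxybenzoic acid | COc1c([C@H](O)CC(C)(C)O)ccc(Oc2c(O)cc(C)cc2CO)c1C(=O)O | target

## Step count and risks

Total step count: 20. Longest linear sequence: 15 steps (steps 1–8 and 14–20, from creosol); the enone branch (steps 9–13) joins at step 14.

Steps most likely to fail:

1. Step 14 (key step). The vinylketene may dimerise, or be captured by the phenol product, faster than it adds to the hindered and only moderately nucleophilic aryloxyalkyne, and the aryl ether chromophores may be photolysed during irradiation. Fallback: ring A is bought and the diaryl ether is made by nucleophilic aromatic substitution, setting out from ring B phenol 6 and returning at aldehyde 29. Commercial 4-fluoro-2-methoxybenzaldehyde (COc1cc(F)ccc1C=O) is treated with B-methallyldiisopinocampheylborane derived from (−)-α-pinene (Brown allylboration, Et2O, −78 °C, then NaOH/H2O2; Re-face addition expected) to give (R)-1-(4-fluoro-2-methoxyphenyl)-3-methylbut-3-en-1-ol F1. Mukaiyama hydration (Co(acac)2, PhSiH3, O2, THF) gives (R)-1-(4-fluoro-2-methoxyphenyl)-3-methylbutane-1,3-diol F2, and 2-methoxypropene/PPTS gives (4R)-4-(4-fluoro-2-methoxyphenyl)-2,2,6,6-tetramethyl-1,3-dioxane F3. Lithiation at the ring carbon between OMe and F (n-BuLi, THF, −78 °C) and quenching with DMF give 6-fluoro-2-methoxy-3-[(4R)-2,2,6,6-tetramethyl-1,3-dioxan-4-yl]benzaldehyde F4. Displacement of the fluoride ortho to the formyl group by the potassium salt of 6 (K2CO3, DMF, 90 °C) gives 29, which continues with step 18.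

2. Step 7. The 3-aryloxyprop-2-yn-1-ol may rearrange (Meyer–Schuster type) or hydrate during work-up and on silica, and slow depolymerisation of paraformaldehyde may leave the acetylide to be protonated. Fallback: the free propargylic alcohol is never made. Setting out from 8, acetylide 10 is generated as in step 7 and alkylated at −78 → 0 °C with 4-methoxybenzyl chloromethyl ether (COc1ccc(COCCl)cc1), a known α-chloro ether alkylation of a lithium acetylide. This returns at 12 and replaces steps 7 and 8; it makes no compound outside the list (F0).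

3. Step 12. Cross-metathesis at the hindered allylic acetal carbon may be slow, so that self-metathesis of methyl vinyl ketone and catalyst decay take over. Fallback: setting out from 17, ozonolysis (O3, CH2Cl2, −78 °C; then PPh3) gives (4R)-2,2,6,6-tetramethyl-1,3-dioxane-4-carbaldehyde F5. Wittig olefination with 1-(triphenylphosphoranylidene)propan-2-one (CH2Cl2, 40 °C) then returns at (E)-enone 19.

## Further compounds

F1 | step 14 | (R)-1-(4-fluoro-2-methoxyphenyl)-3-methylbut-3-en-1-ol | COc1cc(F)ccc1[C@H](O)CC(C)=C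
F2 | step 14 | (R)-1-(4-fluoro-2-methoxyphenyl)-3-methylbutane-1,3-diol | COc1cc(F)ccc1[C@H](O)CC(C)(C)O
F3 | step 14 | (4R)-4-(4-fluoro-2-methoxyphenyl)-2,2,6,6-tetramethyl-1,3-dioxane | COc1cc(F)ccc1[C@H]1CC(C)(C)OC(C)(C)O1
F4 | step 14 | 6-fluoro-2-methoxy-3-[(4R)-2,2,6,6-tetramethyl-1,3-dioxan-4-yl]benzaldehyde | COc1c(C=O)c(F)ccc1[C@H]1CC(C)(C)OC(C)(C)O1
F0 | step 7 | none | none
F5 | step 12 | (4R)-2,2,6,6-tetramethyl-1,3-dioxane-4-carbaldehyde | O=C[C@H]1CC(C)(C)OC(C)(C)O1
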